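**Plan**

- Retrosynthesis first returns the enal to a silyl-protected allylic alcohol and the C5 side chain to an acetyl group (acyl–O cut to (R)-2-methylbutanoic acid, then C–H to C=O).
- The benzene ring is then cut at C3a–C7a and C4–C5. C3a and C4 become a terminal alkyne, C7a–C7–C6–C5 become the four carbons of a 6-acetylpyridazine, and O1–C2–C3 is the but-3-ynyloxy tether between them; this fused arene/three-atom tether is what allows an intramolecular pyridazine–alkyne cycloaddition with loss of N2.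
- The precursor is cut at O1–C7a (SNAr), at the C3 ester and at the alkyne (one-carbon homologation of an aldehyde). C3, C2, the vinyl carbon and the CHO carbon are C3, C4, C5 and C6 of D-glucose.
- Forward: diacetone-D-glucose → 5-methylene furanose → C1 excised and alkyne made → pyridazinyl ether → isovalerate → dihydrofuran and benzene rings closed together in one thermal step → reduction, esterification, desilylation, oxidation.
- Stereochemistry: C2 and C3 (cis, R,R) are glucose C4 and C3, never touched; the carbinol centre comes from a CBS reduction; the acid centre is bought as (R)-2-methylbutanoic acid.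

Key step: step 13

Remark: diacetone-D-glucose 1 (the 1,2:5,6-diacetonide of D-glucose) is taken as the commercial starting material. Lactol 10 is handled as the anomeric mixture, since C1 is removed in step 7.

**Route**

Step 1
Reactants: 1 diacetone-D-glucose; 2 2-(bromomethyl)naphthalene
Product: 3 1,2:5,6-di-O-isopropylidene-3-O-(2-naphthylmethyl)-α-D-glucofuranose
Conditions: NaH, DMF, 0 °C → rt
Reagents that add atoms: 2-(bromomethyl)naphthalene 2, BrCc1ccc2ccccc2c1
Why: Williamson etherification of the only free hydroxyl (O3) with a reactive arylmethyl bromide; the 2-naphthylmethyl (NAP) ether tolerates the later acid and base steps and can be removed oxidatively.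

Step 2
Reactants: 3
Product: 4 1,2-O-isopropylidene-3-O-(2-naphthylmethyl)-α-D-glucofuranose (5,6-diol)
Conditions: AcOH/H2O (3:2), rt → 40 °C
Reagents that add atoms: none
Why: Selective acetal hydrolysis, because the terminal 5,6-dioxolane opens far faster in dilute acetic acid than the cis-fused 1,2-acetal.

Step 3
Reactants: 4; 5 tert-butyl(chloro)diphenylsilane (TBDPSCl)
Product: 6 6-O-(tert-butyldiphenylsilyl)-1,2-O-isopropylidene-3-O-(2-naphthylmethyl)-α-D-glucofuranose
Conditions: TBDPSCl, imidazole, CH2Cl2, 0 °C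
Reagents that add atoms: tert-butyl(chloro)diphenylsilane 5, CC(C)(C)[Si](Cl)(c1ccccc1)c1ccccc1
Why: Silylation with the bulky chlorosilane should take the primary O6 in preference to the secondary O5, and the TBDPS ether is acid-stable enough for step 6.

Step 4
Reactants: 6
Product: 7 6-O-(tert-butyldiphenylsilyl)-1,2-O-isopropylidene-3-O-(2-naphthylmethyl)-α-D-xylo-hexofuranos-5-ulose
Conditions: Dess–Martin periodinane, CH2Cl2, 0 °C → rt
Reagents that add atoms: none
Why: Dess–Martin oxidation of the secondary C5 alcohol under near-neutral conditions, which should leave the adjacent C4 centre unepimerised.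

Step 5
Reactants: 7; 8 methyltriphenylphosphonium bromide
Product: 9 6-O-(tert-butyldiphenylsilyl)-5-deoxy-1,2-O-isopropylidene-5-methylidene-3-O-(2-naphthylmethyl)-α-D-xylo-hexofuranose
Conditions: Ph3PCH3Br, KOtBu, THF, 0 °C; then 7, −78 → 0 °C
Reagents that add atoms: methyltriphenylphosphonium bromide 8, C[P+](c1ccccc1)(c1ccccc1)c1ccccc1.[Br-]
Why: Wittig methylenation with the non-stabilised ylide, which adds to the ketone at low temperature faster than it enolises it towards C4.

Step 6
Reactants: 9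
Product: 10 6-O-(tert-butyldiphenylsilyl)-5-deoxy-5-methylidene-3-O-(2-naphthylmethyl)-D-xylo-hexofuranose (lactol, both anomers)
Conditions: AcOH/H2O (4:1), 80 °C
Reagents that add atoms: water, O (possible source of the anomeric hydroxyl oxygen)
Why: Acid hydrolysis of the remaining 1,2-acetal; NAP and TBDPS ethers are known to withstand hot aqueous acetic acid, and the alkene is deactivated towards protonation by its two allylic oxygens.

Step 7
Reactants: 10
Product: 11 (2S,3R)-4-[(tert-butyldiphenylsilyl)oxymethyl]-3-formyloxy-2-(2-naphthylmethoxy)pent-4-enal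
Conditions: NaIO4, THF/H2O, 0 °C → rt
Reagents that add atoms: none
Why: Malaprade glycol cleavage of the C1–C2 diol of the lactol; C1 stays on O4 as a formate, which keeps O4 distinct from O3 and frees the glucose C2 aldehyde.

Step 8
Reactants: 11; 12 dimethyl (1-diazo-2-oxopropyl)phosphonate
Product: 14 (3R,4R)-2-[(tert-butyldiphenylsilyl)oxymethyl]-4-(2-naphthylmethoxy)hex-1-en-5-yn-3-ol, via hydroxy aldehyde 13 (not isolated)
Conditions: dimethyl (1-diazo-2-oxopropyl)phosphonate, K2CO3, MeOH, 0 °C → rt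
Reagents that add atoms: dimethyl (1-diazo-2-oxopropyl)phosphonate 12, COP(=O)(OC)C(=[N+]=[N-])C(C)=O
Why: Seyferth–Gilbert homologation in its Ohira–Bestmann form, in which methoxide removes the formate and unmasks the diazomethylphosphonate anion, which converts the aldehyde into the terminal alkyne under carbonate conditions mild enough to keep the α-alkoxy centre.

Step 9
Reactants: 15 3,6-dichloropyridazine; 16 tributyl(1-ethoxyvinyl)stannane
Product: 17 3-chloro-6-(1-ethoxyvinyl)pyridazine
Conditions: PdCl2(PPh3)2 (5 mol%), DMF, 90 °C, 15 in excess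
Reagents that add atoms: tributyl(1-ethoxyvinyl)stannane 16, CCCC[Sn](CCCC)(CCCC)C(=C)OCC
Why: Stille coupling of an activated heteroaryl chloride; excess dichloride and the lower reactivity of the donor-substituted product should hold it at mono-substitution, and the masked acetyl group is installed before any allylic ether or alkyne is exposed to palladium.

Step 10
Reactants: 14; 17
Product: 19 1-(6-{[(3R,4R)-2-[(tert-butyldiphenylsilyl)oxymethyl]-4-(2-naphthylmethoxy)hex-1-en-5-yn-3-yl]oxy}pyridazin-3-yl)ethan-1-one, via enol ether 18 (not isolated)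
Conditions: NaH, THF/DMF, 0 °C; 17, rt → 45 °C; then 1 M HCl, THF, rt
Reagents that add atoms: 3-chloro-6-(1-ethoxyvinyl)pyridazine 17, C=C(OCC)c1ccc(Cl)nn1; water, O
Why: Nucleophilic aromatic substitution (addition–elimination) of the C3-alkoxide at the chlorodiazine forms the O–aryl bond without touching the carbinol carbon, so its configuration is retained, and dilute acid then hydrolyses the enol ether to the methyl ketone.

Step 11
Reactants: 19
Product: 20 1-(6-{[(3R,4R)-2-[(tert-butyldiphenylsilyl)oxymethyl]-4-hydroxyhex-1-en-5-yn-3-yl]oxy}pyridazin-3-yl)ethan-1-one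
Conditions: DDQ, CH2Cl2/pH 7 buffer, rt
Reagents that add atoms: none
Why: Oxidative cleavage of the 2-naphthylmethyl ether by DDQ (hydride abstraction, then hydrolysis of the oxocarbenium ion), which leaves the alkene, alkyne, silyl ether and electron-poor diazine alone.

Step 12
Reactants: 20; 21 3-methylbutanoyl chloride (isovaleryl chloride)
Product: 22 (3R,4R)-4-[(6-acetylpyridazin-3-yl)oxy]-5-[(tert-butyldiphenylsilyl)oxymethyl]hex-5-en-1-yn-3-yl 3-methylbutanoate
Conditions: isovaleryl chloride, pyridine, 4-(dimethylamino)pyridine (cat.), CH2Cl2, 0 °C → rt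
Reagents that add atoms: 3-methylbutanoyl chloride 21, CC(C)CC(=O)Cl
Why: Nucleophile-catalysed acylation of the propargylic alcohol at oxygen, hence with retention, under conditions too weakly basic for aryl migration between the two vicinal oxygens.

Step 13
Reactants: 22
Product: 24 (2R,3R)-5-acetyl-2-{3-[(tert-butyldiphenylsilyl)oxy]prop-1-en-2-yl}-2,3-dihydro-1-benzofuran-3-yl 3-methylbutanoate (cis), via bridged azo adduct 23 (not isolated)
Conditions: 1,2-dichlorobenzene (degassed, 0.02 M), 2,6-di-tert-butyl-4-methylphenol (cat.), 170 °C, sealed tube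
Reagents that add atoms: none
Why: The tethered terminal alkyne adds across C3 and C6 of the acetylpyridazine in a [4+2] cycloaddition controlled by the low-lying diazine LUMO, and the resulting 2,3-diazabicyclo[2.2.2]octatriene 23 expels N2 by retro-[4+2] to become the benzene ring. The closest known reaction is the thermal conversion of 3-(but-3-ynyloxy)pyridazines into 2,3-dihydrobenzofurans. The dihydrofuran ring closes in the cycloaddition itself, by C3a–C7a bond formation through the three-atom O1–C2–C3 tether in the fused mode, and the benzene ring closes by C4–C5 bond formation followed by the cycloreversion. No stereocentre is created, and C2 and C3 keep the configuration of glucose C4 and C3 because none of their bonds is made or broken. The step needs regioselectivity, which the tether length enforces (the acetyl carbon must end at C5, para to O1), and chemoselectivity over O-to-N allyl shift of the pyridazinyl ether and loss of isovaleric acid, which the acetyl group and the doubly substituted tether should secure by bringing the cycloaddition into a temperature range where both are slow.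

Step 14
Reactants: 24
Product: 26 (2R,3R)-2-{3-[(tert-butyldiphenylsilyl)oxy]prop-1-en-2-yl}-5-[(1R)-1-hydroxyethyl]-2,3-dihydro-1-benzofuran-3-yl 3-methylbutanoate, via catechol borate 25 (not isolated)
Conditions: (S)-2-methyl-CBS-oxazaborolidine [(S)-1-methyl-3,3-diphenyltetrahydro-1H,3H-pyrrolo[1,2-c][1,3,2]oxazaborole] (20 mol%), catecholborane, toluene, −78 → −40 °C; then MeOH, aqueous NaHCO3
Reagents that add atoms: none
Why: Corey–Bakshi–Shibata reduction, in which the (S)-oxazaborolidine delivers hydride to the aryl methyl ketone with aryl as the large group to give the (R)-carbinol under catalyst control, and catecholborane at low temperature should not hydroborate the 1,1-disubstituted alkene or touch the ester.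

Step 15
Reactants: 26; 27 (R)-2-methylbutanoic acid
Product: 28 (2R,3R)-2-{3-[(tert-butyldiphenylsilyl)oxy]prop-1-en-2-yl}-5-{(1R)-1-[(2R)-2-methylbutanoyloxy]ethyl}-2,3-dihydro-1-benzofuran-3-yl 3-methylbutanoate
Conditions: (R)-2-methylbutanoic acid, DCC, 4-(dimethylamino)pyridine (cat.), CH2Cl2, 0 °C → rt
Reagents that add atoms: (R)-2-methylbutanoic acid 27, OC(=O)[C@H](C)CC
Why: Steglich esterification acylates the carbinol oxygen, so the benzylic centre is retained, and the low temperature and catalytic amount of nucleophilic catalyst should keep the α-centre of the acid intact.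

Step 16
Reactants: 28
Product: 29 (2R,3R)-2-(3-hydroxyprop-1-en-2-yl)-5-{(1R)-1-[(2R)-2-methylbutanoyloxy]ethyl}-2,3-dihydro-1-benzofuran-3-yl 3-methylbutanoate
Conditions: HF·pyridine, pyridine, THF, 0 °C → rt
Reagents that add atoms: none
Why: Fluoride-driven desilylation of the primary silyl ether in a pyridine-buffered medium that is neither basic enough to eliminate the C3 ester nor acidic enough to ionise the benzylic ester.

Step 17
Reactants: 29
Product: 30 (2R,3R)-5-{(1R)-1-[(2R)-2-methylbutanoyloxy]ethyl}-2-(3-oxoprop-1-en-2-yl)-2,3-dihydro-1-benzofuran-3-yl 3-methylbutanoate (CNP0154159.2)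
Conditions: MnO2 (activated, excess), CH2Cl2, rt
Reagents that add atoms: none
Why: Heterogeneous MnO2 oxidation selective for the allylic alcohol gives the 2-substituted acrolein under neutral conditions that should not epimerise C2 or eliminate the C3 ester.

**Compound list**

1 | 1,2:5,6-di-O-isopropylidene-α-D-glucofuranose (diacetone-D-glucose) | CC1(C)OC[C@@H](O1)[C@H]1O[C@@H]2OC(C)(C)O[C@@H]2[C@H]1O | starting material
2 | 2-(bromomethyl)naphthalene | BrCc1ccc2ccccc2c1 | starting material
3 | 1,2:5,6-di-O-isopropylidene-3-O-(2-naphthylmethyl)-α-D-glucofuranose | CC1(C)OC[C@@H](O1)[C@H]1O[C@@H]2OC(C)(C)O[C@@H]2[C@H]1OCc1ccc2ccccc2c1 | intermediate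
4 | 1,2-O-isopropylidene-3-O-(2-naphthylmethyl)-α-D-glucofuranose | OC[C@@H](O)[C@H]1O[C@@H]2OC(C)(C)O[C@@H]2[C@H]1OCc1ccc2ccccc2c1 | intermediate
5 | tert-butyl(chloro)diphenylsilane | CC(C)(C)[Si](Cl)(c1ccccc1)c1ccccc1 | starting material
6 | 6-O-(tert-butyldiphenylsilyl)-1,2-O-isopropylidene-3-O-(2-naphthylmethyl)-α-D-glucofuranose | CC(C)(C)[Si](OC[C@@H](O)[C@H]1O[C@@H]2OC(C)(C)O[C@@H]2[C@H]1OCc1ccc2ccccc2c1)(c1ccccc1)c1ccccc1 | intermediate
7 | 6-O-(tert-butyldiphenylsilyl)-1,2-O-isopropylidene-3-O-(2-naphthylmethyl)-α-D-xylo-hexofuranos-5-ulose | CC(C)(C)[Si](OCC(=O)[C@H]1O[C@@H]2OC(C)(C)O[C@@H]2[C@H]1OCc1ccc2ccccc2c1)(c1ccccc1)c1ccccc1 | intermediate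
8 | methyltriphenylphosphonium bromide | C[P+](c1ccccc1)(c1ccccc1)c1ccccc1.[Br-] | starting material
9 | 6-O-(tert-butyldiphenylsilyl)-5-deoxy-1,2-O-isopropylidene-5-methylidene-3-O-(2-naphthylmethyl)-α-D-xylo-hexofuranose | CC(C)(C)[Si](OCC(=C)[C@H]1O[C@@H]2OC(C)(C)O[C@@H]2[C@H]1OCc1ccc2ccccc2c1)(c1ccccc1)c1ccccc1 | intermediate
10 | 6-O-(tert-butyldiphenylsilyl)-5-deoxy-5-methylidene-3-O-(2-naphthylmethyl)-D-xylo-hexofuranose (both anomers) | CC(C)(C)[Si](OCC(=C)[C@H]1OC(O)[C@H](O)[C@H]1OCc1ccc2ccccc2c1)(c1ccccc1)c1ccccc1 | intermediate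
11 | (2S,3R)-4-[(tert-butyldiphenylsilyl)oxymethyl]-3-formyloxy-2-(2-naphthylmethoxy)pent-4-enal | O=C[C@@H](OCc1ccc2ccccc2c1)[C@H](OC=O)C(=C)CO[Si](c1ccccc1)(c1ccccc1)C(C)(C)C | intermediate
12 | dimethyl (1-diazo-2-oxopropyl)phosphonate | COP(=O)(OC)C(=[N+]=[N-])C(C)=O | starting material
13 | (2S,3R)-4-[(tert-butyldiphenylsilyl)oxymethyl]-3-hydroxy-2-(2-naphthylmethoxy)pent-4-enal | O=C[C@@H](OCc1ccc2ccccc2c1)[C@H](O)C(=C)CO[Si](c1ccccc1)(c1ccccc1)C(C)(C)C | intermediate
14 | (3R,4R)-2-[(tert-butyldiphenylsilyl)oxymethyl]-4-(2-naphthylmethoxy)hex-1-en-5-yn-3-ol | C#C[C@@H](OCc1ccc2ccccc2c1)[C@H](O)C(=C)CO[Si](c1ccccc1)(c1ccccc1)C(C)(C)C | intermediate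
15 | 3,6-dichloropyridazine | Clc1ccc(Cl)nn1 | starting material
16 | tributyl(1-ethoxyvinyl)stannane | CCCC[Sn](CCCC)(CCCC)C(=C)OCC | starting material
17 | 3-chloro-6-(1-ethoxyvinyl)pyridazine | C=C(OCC)c1ccc(Cl)nn1 | intermediate
18 | 3-(1-ethoxyvinyl)-6-{[(3R,4R)-2-[(tert-butyldiphenylsilyl)oxymethyl]-4-(2-naphthylmethoxy)hex-1-en-5-yn-3-yl]oxy}pyridazine | C#C[C@@H](OCc1ccc2ccccc2c1)[C@H](Oc1ccc(C(=C)OCC)nn1)C(=C)CO[Si](c1ccccc1)(c1ccccc1)C(C)(C)C | intermediate
19 | 1-(6-{[(3R,4R)-2-[(tert-butyldiphenylsilyl)oxymethyl]-4-(2-naphthylmethoxy)hex-1-en-5-yn-3-yl]oxy}pyridazin-3-yl)ethan-1-one | C#C[C@@H](OCc1ccc2ccccc2c1)[C@H](Oc1ccc(C(C)=O)nn1)C(=C)CO[Si](c1ccccc1)(c1ccccc1)C(C)(C)C | intermediate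
20 | 1-(6-{[(3R,4R)-2-[(tert-butyldiphenylsilyl)oxymethyl]-4-hydroxyhex-1-en-5-yn-3-yl]oxy}pyridazin-3-yl)ethan-1-one | C#C[C@@H](O)[C@H](Oc1ccc(C(C)=O)nn1)C(=C)CO[Si](c1ccccc1)(c1ccccc1)C(C)(C)C | intermediate
21 | 3-methylbutanoyl chloride (isovaleryl chloride) | CC(C)CC(=O)Cl | starting material
22 | (3R,4R)-4-[(6-acetylpyridazin-3-yl)oxy]-5-[(tert-butyldiphenylsilyl)oxymethyl]hex-5-en-1-yn-3-yl 3-methylbutanoate | C#C[C@@H](OC(=O)CC(C)C)[C@H](Oc1ccc(C(C)=O)nn1)C(=C)CO[Si](c1ccccc1)(c1ccccc1)C(C)(C)C | intermediate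
23 | bridged azo cycloadduct: 2,3-diazabicyclo[2.2.2]octa-2,5,7-triene fused to the dihydrofuran (bridgehead configuration left open; both forms lead to 24) | C=C(CO[Si](c1ccccc1)(c1ccccc1)C(C)(C)C)[C@H]1OC23C=CC(C(C)=O)(N=N2)C=C3[C@H]1OC(=O)CC(C)C | intermediate
24 | (2R,3R)-5-acetyl-2-{3-[(tert-butyldiphenylsilyl)oxy]prop-1-en-2-yl}-2,3-dihydro-1-benzofuran-3-yl 3-methylbutanoate | C=C(CO[Si](c1ccccc1)(c1ccccc1)C(C)(C)C)[C@H]1Oc2ccc(C(C)=O)cc2[C@H]1OC(=O)CC(C)C | intermediate
25 | catechol borate (1,3,2-benzodioxaborol-2-yl ether) of carbinol 26 | C=C(CO[Si](c1ccccc1)(c1ccccc1)C(C)(C)C)[C@H]1Oc2ccc([C@@H](C)OB3Oc4ccccc4O3)cc2[C@H]1OC(=O)CC(C)C | intermediate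
26 | (2R,3R)-2-{3-[(tert-butyldiphenylsilyl)oxy]prop-1-en-2-yl}-5-[(1R)-1-hydroxyethyl]-2,3-dihydro-1-benzofuran-3-yl 3-methylbutanoate | C=C(CO[Si](c1ccccc1)(c1ccccc1)C(C)(C)C)[C@H]1Oc2ccc([C@@H](C)O)cc2[C@H]1OC(=O)CC(C)C | intermediate
27 | (R)-2-methylbutanoic acid | OC(=O)[C@H](C)CC | starting material
28 | (2R,3R)-2-{3-[(tert-butyldiphenylsilyl)oxy]prop-1-en-2-yl}-5-{(1R)-1-[(2R)-2-methylbutanoyloxy]ethyl}-2,3-dihydro-1-benzofuran-3-yl 3-methylbutanoate | C=C(CO[Si](c1ccccc1)(c1ccccc1)C(C)(C)C)[C@H]1Oc2ccc([C@@H](C)OC(=O)[C@H](C)CC)cc2[C@H]1OC(=O)CC(C)C | intermediate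
29 | (2R,3R)-2-(3-hydroxyprop-1-en-2-yl)-5-{(1R)-1-[(2R)-2-methylbutanoyloxy]ethyl}-2,3-dihydro-1-benzofuran-3-yl 3-methylbutanoate | C=C(CO)[C@H]1Oc2ccc([C@@H](C)OC(=O)[C@H](C)CC)cc2[C@H]1OC(=O)CC(C)C | intermediate
30 | (2R,3R)-5-{(1R)-1-[(2R)-2-methylbutanoyloxy]ethyl}-2-(3-oxoprop-1-en-2-yl)-2,3-dihydro-1-benzofuran-3-yl 3-methylbutanoate | C=C(C=O)[C@H]1Oc2ccc([C@@H](C)OC(=O)[C@H](C)CC)cc2[C@H]1OC(=O)CC(C)C | target

**Count**

Total steps: 17. Longest linear sequence: 16 steps (steps 1–8 and 10–17 from 1); step 9 is a one-step side branch.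

**Steps most likely to fail**

Step 13. At the temperature the cycloaddition needs, isovaleric acid may be lost from C3 with aromatisation to the benzofuran, or the allylic pyridazinyl ether may shift from O to N before the rings close. The fallback moves the thermal step to the ether stage, where no acyloxy leaving group is present and a higher temperature can be used. Starting from 19, heating in 1,2-dichlorobenzene at 170–200 °C should give (2R,3R)-1-[2-{3-[(tert-butyldiphenylsilyl)oxy]prop-1-en-2-yl}-3-(2-naphthylmethoxy)-2,3-dihydro-1-benzofuran-5-yl]ethan-1-one F1. DDQ in wet CH2Cl2 should then free the cis-3-hydroxy compound (2R,3R)-1-[2-{3-[(tert-butyldiphenylsilyl)oxy]prop-1-en-2-yl}-3-hydroxy-2,3-dihydro-1-benzofuran-5-yl]ethan-1-one F2. Acylation of F2 with isovaleryl chloride, pyridine and catalytic 4-(dimethylamino)pyridine returns to the route at 24.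

Step 8. Under carbonate in methanol the β-formyloxy (then β-hydroxy) aldehyde may undergo β-elimination, retro-aldol cleavage or epimerisation at the α-alkoxy carbon faster than it is homologated. The fallback forms the alkyne without exposing the aldehyde to base. Starting from 11, CBr4 and PPh3 with Zn dust in CH2Cl2 at 0 °C (Corey–Fuchs olefination) should give the dibromoalkene formate (3R,4R)-1,1-dibromo-5-[(tert-butyldiphenylsilyl)oxymethyl]-3-(2-naphthylmethoxy)hexa-1,5-dien-4-yl formate F3. With the aldehyde gone, K2CO3 in MeOH at 0 °C should remove the formate to give the dibromo alcohol (3R,4R)-6,6-dibromo-2-[(tert-butyldiphenylsilyl)oxymethyl]-4-(2-naphthylmethoxy)hexa-1,5-dien-3-ol F4. n-BuLi (about three equivalents) in THF at −78 °C, followed by aqueous NH4Cl, should convert F4 into the alkyne by bromine–lithium exchange and rearrangement, returning to the route at 14.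

Step 10. Substitution at the less activated chloro(alkenyl)pyridazine by a hindered secondary alkoxide may be slow, and on prolonged warming the silyl group may migrate to the alkoxide or the alkyne may isomerise. The fallback uses the more electrophilic dichloride and introduces the acetyl equivalent afterwards. Starting from 14, NaH and 3,6-dichloropyridazine 15 in THF at 0 °C → rt should give 3-chloro-6-{[(3R,4R)-2-[(tert-butyldiphenylsilyl)oxymethyl]-4-(2-naphthylmethoxy)hex-1-en-5-yn-3-yl]oxy}pyridazine F5. Stille coupling of F5 with stannane 16 (PdCl2(PPh3)2, toluene, 90 °C, no copper salt) returns to the route at enol ether 18, which is hydrolysed to 19 as in step 10. In that coupling, oxidative addition of zerovalent palladium into the activated C–Cl bond must outrun ionisation of the allylic ether.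

**Further compounds**

F1 | step 13 | (2R,3R)-1-[2-{3-[(tert-butyldiphenylsilyl)oxy]prop-1-en-2-yl}-3-(2-naphthylmethoxy)-2,3-dihydro-1-benzofuran-5-yl]ethan-1-one | C=C(CO[Si](c1ccccc1)(c1ccccc1)C(C)(C)C)[C@H]1Oc2ccc(C(C)=O)cc2[C@H]1OCc1ccc2ccccc2c1
F2 | step 13 | (2R,3R)-1-[2-{3-[(tert-butyldiphenylsilyl)oxy]prop-1-en-2-yl}-3-hydroxy-2,3-dihydro-1-benzofuran-5-yl]ethan-1-one | C=C(CO[Si](c1ccccc1)(c1ccccc1)C(C)(C)C)[C@H]1Oc2ccc(C(C)=O)cc2[C@H]1O
F3 | step 8 | (3R,4R)-1,1-dibromo-5-[(tert-butyldiphenylsilyl)oxymethyl]-3-(2-naphthylmethoxy)hexa-1,5-dien-4-yl formate | BrC(Br)=C[C@@H](OCc1ccc2ccccc2c1)[C@H](OC=O)C(=C)CO[Si](c1ccccc1)(c1ccccc1)C(C)(C)C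
F4 | step 8 | (3R,4R)-6,6-dibromo-2-[(tert-butyldiphenylsilyl)oxymethyl]-4-(2-naphthylmethoxy)hexa-1,5-dien-3-ol | BrC(Br)=C[C@@H](OCc1ccc2ccccc2c1)[C@H](O)C(=C)CO[Si](c1ccccc1)(c1ccccc1)C(C)(C)C
F5 | step 10 | 3-chloro-6-{[(3R,4R)-2-[(tert-butyldiphenylsilyl)oxymethyl]-4-(2-naphthylmethoxy)hex-1-en-5-yn-3-yl]oxy}pyridazine | C#C[C@@H](OCc1ccc2ccccc2c1)[C@H](Oc1ccc(Cl)nn1)C(=C)CO[Si](c1ccccc1)(c1ccccc1)C(C)(C)C
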